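**Retrosynthetic overview**
1. Petrosin A (meso: two mirror-image quinolizidinone halves joined head to tail) ⇐ macrocyclic bis(β-keto ester) by double dealkoxycarbonylation; C1 and C3 settle thermodynamically last.
2. Macrocycle ⇐ two C1–CH2 alkylations of ring-A β-keto esters by the 5-halopentyl arm on C9 of the other half; the first joins the 9S half to the 9R half (only the cross-coupling can occur), the second closes the 16-membered ring.
3. Ring A (4-piperidone) of each half ⇐ aza-Michael addition to methyl methacrylate plus Dieckmann condensation on a trans-2,3-disubstituted piperidine.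
4. Ring B (piperidine) ⇐ key ring expansion: reductive Beckmann rearrangement of a trans-2,3-disubstituted cyclopentanone oxime, the future C9a migrating to nitrogen with retention.
5. C9/C9a ⇐ copper-catalysed asymmetric conjugate addition of one batch of 5-chloropentylzirconocene to cyclopentenone plus anti enolate alkylation; the two ligand enantiomers give the two halves. Ring order: ring B, ring A, macrocycle.

Assumption: the given descriptors define the achiral, centrosymmetric meso diastereomer, (1R,3R,9S,9aS) in one quinolizidinone and (1S,3S,9R,9aR) in the other (quinolizidine locants N5/C9a; ring A = N5,C4,C3,C2,C1,C9a; ring B = N5,C6–C9,C9a), so the two halves are made as mirror images.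

**Step 1**
Reactants: 1 5-chloropent-1-ene
Product: 2 chlorobis(cyclopentadienyl)(5-chloropentyl)zirconium
Conditions: Cp2Zr(H)Cl (1.0 equiv), CH2Cl2, rt, 30 min, argon; the clear yellow solution is divided into two equal portions and used the same day
Reagents that add atoms: chlorobis(cyclopentadienyl)hydridozirconium Cp2Zr(H)Cl, [H][Zr](Cl)(C1C=CC=C1)C1C=CC=C1
Why: Hydrozirconation adds Zr–H syn across the terminal alkene with zirconium at the terminal carbon, and the primary alkyl chloride is inert, so one batch of the primary alkylzirconocene serves both enantiomeric series.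

**Step 2**
Reactants: 2 chlorobis(cyclopentadienyl)(5-chloropentyl)zirconium; 3 cyclopent-2-en-1-one; 4 methyl bromoacetate
Product: 7 methyl 2-[(1R,2S)-2-(5-chloropentyl)-5-oxocyclopentyl]acetate, via silyl enol ether 5 (not isolated), via lithium enolate 6 (not isolated)
Conditions: first portion of 2 in CH2Cl2; 3, CuCl (10 mol %), AgOSO2CF3 (11 mol %), binaphthol/bis(1-phenylethyl)amine phosphoramidite (S,R,R)-PA (10 mol %; taken as the enantiomer giving the 3S adduct, otherwise the ligands of steps 2 and 6 are swapped), Me3SiCl, Et2O, rt; dilute with pentane, filter through Celite, concentrate; MeLi, THF, 0 °C; then 4, DMPU, −78 to −30 °C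
Reagents that add atoms: none
Why: Copper-catalysed asymmetric conjugate addition of the alkylzirconocene to 3 (ligand-controlled face selection, silyl trapping) sets the future C9 as S, and the regiodefined lithium enolate 6 is alkylated by 4 anti to the new side chain, setting the future C9a trans (three-component conjugate addition/enolate alkylation).

**Step 3**
Reactants: 7 methyl 2-[(1R,2S)-2-(5-chloropentyl)-5-oxocyclopentyl]acetate
Product: 8 methyl 2-[(1R,2S,5E)-2-(5-chloropentyl)-5-(hydroxyimino)cyclopentyl]acetate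
Conditions: NH2OH·HCl, NaOAc, MeOH, rt; minor Z isomer removed and re-equilibrated (HCl, MeOH)
Reagents that add atoms: hydroxylamine hydrochloride, Cl.NO
Why: Oxime condensation; the hydroxyl settles anti to the more substituted α-carbon (E isomer, which cannot lactonise onto the ester), the geometry needed for migration of that carbon, and the trans ring stereocentres are untouched.

**Step 4**
Reactants: 8 methyl 2-[(1R,2S,5E)-2-(5-chloropentyl)-5-(hydroxyimino)cyclopentyl]acetate
Product: 11 methyl 2-[(2R,3S)-3-(5-chloropentyl)piperidin-2-yl]acetate, via imidoyl triflate 9 (not isolated), via cyclic imine 10 (not isolated)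
Conditions: (CF3SO2)2O (1.05 equiv), 2-fluoropyridine, CH2Cl2, −78 to 0 °C; then NaBH4, MeOH, 0 °C to rt
Reagents that add atoms: none
Why: Proposed new method: O-triflation of the E-oxime should trigger Beckmann migration of the anti, more substituted ring carbon (future C9a, with retention) to cyclic imidoyl triflate 9, the same species that (CF3SO2)2O activation of a secondary lactam gives and that NaBH4 is known to reduce to the amine, so hydride added to the same flask should give the ring-expanded piperidine with ester and alkyl chloride intact; the closest known reactions are the DIBAL-H/organoaluminium reductive Beckmann rearrangement of oxime sulfonates and the (CF3SO2)2O/NaBH4 reduction of secondary amides.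

**Step 5**
Reactants: 11 methyl 2-[(2R,3S)-3-(5-chloropentyl)piperidin-2-yl]acetate; 12 methyl methacrylate
Product: 14 methyl (3R,9S,9aS)-9-(5-chloropentyl)-3-methyl-2-oxooctahydro-2H-quinolizine-1-carboxylate, via amino diester 13 (not isolated)
Conditions: 12 (3 equiv), MeOH, 60 °C; evaporate; KOt-Bu, THF, 0 °C to rt; AcOH quench
Reagents that add atoms: none
Why: Aza-Michael addition of the secondary amine to 12, then Dieckmann condensation, which funnels to the one β-keto ester that keeps an acidic C–H between its carbonyls (acetate enolate onto the propanoate ester) and so closes ring A; C9 and C9a are untouched and the C3 methyl equilibrates to equatorial.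

**Step 6**
Reactants: 2 chlorobis(cyclopentadienyl)(5-chloropentyl)zirconium; 3 cyclopent-2-en-1-one; 4 methyl bromoacetate
Product: 17 methyl 2-[(1S,2R)-2-(5-chloropentyl)-5-oxocyclopentyl]acetate, via silyl enol ether 15 (not isolated), via lithium enolate 16 (not isolated)
Conditions: second portion of 2 in CH2Cl2; 3, CuCl (10 mol %), AgOSO2CF3 (11 mol %), enantiomeric phosphoramidite (R,S,S)-PA (10 mol %), Me3SiCl, Et2O, rt; dilute with pentane, filter through Celite, concentrate; MeLi, THF, 0 °C; then 4, DMPU, −78 to −30 °C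
Reagents that add atoms: none
Why: Mirror image of step 2: with the enantiomeric ligand the copper-catalysed asymmetric conjugate addition sets the future C9 as R and the anti enolate alkylation again sets the neighbouring centre trans.

**Step 7**
Reactants: 17 methyl 2-[(1S,2R)-2-(5-chloropentyl)-5-oxocyclopentyl]acetate
Product: 18 methyl 2-[(1S,2R,5E)-2-(5-chloropentyl)-5-(hydroxyimino)cyclopentyl]acetate
Conditions: NH2OH·HCl, NaOAc, MeOH, rt; minor Z isomer removed and re-equilibrated (HCl, MeOH)
Reagents that add atoms: hydroxylamine hydrochloride, Cl.NO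
Why: Oxime condensation as in step 3, giving the E isomer with the hydroxyl anti to the substituted α-carbon.

**Step 8**
Reactants: 18 methyl 2-[(1S,2R,5E)-2-(5-chloropentyl)-5-(hydroxyimino)cyclopentyl]acetate
Product: 21 methyl 2-[(2S,3R)-3-(5-chloropentyl)piperidin-2-yl]acetate, via imidoyl triflate 19 (not isolated), via cyclic imine 20 (not isolated)
Conditions: (CF3SO2)2O (1.05 equiv), 2-fluoropyridine, CH2Cl2, −78 to 0 °C; then NaBH4, MeOH, 0 °C to rt
Reagents that add atoms: none
Why: Proposed new method: as in step 4, triflation-triggered Beckmann migration of the anti substituted carbon with retention gives the cyclic imidoyl triflate, which NaBH4 reduces in the same flask to the ring-expanded piperidine; closest known reactions are the DIBAL-H reductive Beckmann rearrangement and the (CF3SO2)2O/NaBH4 reduction of secondary amides.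

**Step 9**
Reactants: 21 methyl 2-[(2S,3R)-3-(5-chloropentyl)piperidin-2-yl]acetate; 12 methyl methacrylate
Product: 22 methyl 3-[(2S,3R)-3-(5-chloropentyl)-2-(2-methoxy-2-oxoethyl)piperidin-1-yl]-2-methylpropanoate
Conditions: 12 (3 equiv), MeOH, 60 °C
Reagents that add atoms: none
Why: Aza-Michael (conjugate) addition; stopping at the diester keeps this half free of any C–H acid that K2CO3 could deprotonate in step 11 (the new methyl-bearing centre forms as a mixture and is corrected at the end).

**Step 10**
Reactants: 22 methyl 3-[(2S,3R)-3-(5-chloropentyl)-2-(2-methoxy-2-oxoethyl)piperidin-1-yl]-2-methylpropanoate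
Product: 23 methyl 3-[(2S,3R)-3-(5-iodopentyl)-2-(2-methoxy-2-oxoethyl)piperidin-1-yl]-2-methylpropanoate
Conditions: NaI, acetone, reflux; used at once
Reagents that add atoms: sodium iodide, [Na+].[I-]
Why: Finkelstein halide exchange driven by NaCl precipitation creates the one alkylating terminus of the route.

**Step 11**
Reactants: 14 methyl (3R,9S,9aS)-9-(5-chloropentyl)-3-methyl-2-oxooctahydro-2H-quinolizine-1-carboxylate; 23 methyl 3-[(2S,3R)-3-(5-iodopentyl)-2-(2-methoxy-2-oxoethyl)piperidin-1-yl]-2-methylpropanoate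
Product: 24 methyl (3R,9S,9aS)-9-(5-chloropentyl)-1-{5-[(2S,3R)-1-(3-methoxy-2-methyl-3-oxopropyl)-2-(2-methoxy-2-oxoethyl)piperidin-3-yl]pentyl}-3-methyl-2-oxooctahydro-2H-quinolizine-1-carboxylate
Conditions: K2CO3, DMF, rt to 40 °C
Reagents that add atoms: none
Why: C-alkylation (SN2) of the potassium enolate of the cyclic β-keto ester by the primary iodide; the chloride of 14 is inert and 23 has no nucleophilic carbon, so only the heterochiral cross-coupling can occur (the new quaternary C1 centre is removed in step 14).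

**Step 12**
Reactants: 24 methyl (3R,9S,9aS)-9-(5-chloropentyl)-1-{5-[(2S,3R)-1-(3-methoxy-2-methyl-3-oxopropyl)-2-(2-methoxy-2-oxoethyl)piperidin-3-yl]pentyl}-3-methyl-2-oxooctahydro-2H-quinolizine-1-carboxylate
Product: 25 methyl (3R,9S,9aS)-9-(5-chloropentyl)-1-{5-[(3S,9R,9aR)-1-(methoxycarbonyl)-3-methyl-2-oxooctahydro-2H-quinolizin-9-yl]pentyl}-3-methyl-2-oxooctahydro-2H-quinolizine-1-carboxylate
Conditions: KN(SiMe3)2 (3.2 equiv), THF, −78 to 0 °C; AcOH quench
Reagents that add atoms: none
Why: Dieckmann condensation closes ring A of the second half exactly as in step 5, while excess base parks the ketone of the first half as its enolate so that the quaternary β-keto ester is not cleaved.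

**Step 13**
Reactants: 25 methyl (3R,9S,9aS)-9-(5-chloropentyl)-1-{5-[(3S,9R,9aR)-1-(methoxycarbonyl)-3-methyl-2-oxooctahydro-2H-quinolizin-9-yl]pentyl}-3-methyl-2-oxooctahydro-2H-quinolizine-1-carboxylate
Product: 27 dimethyl petrosin A 1,1′-dicarboxylate (16-membered macrocyclic bis-β-keto ester; C1 centres undefined), via iodide 26 (not isolated)
Conditions: NaI (5 equiv), Cs2CO3, MeCN, 80 °C, syringe-pump addition (final 2 mM)
Reagents that add atoms: none
Why: Finkelstein exchange feeds iodide 26 in low stationary concentration to the caesium enolate of the one enolisable β-keto ester, and intramolecular C-alkylation under high dilution closes the 16-membered ring (macrocyclising β-keto ester alkylation).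

**Step 14**
Reactants: 27 dimethyl petrosin A 1,1′-dicarboxylate
Product: 28 petrosin A
Conditions: LiCl, H2O, DMSO, 150 °C; then DBU (cat.), MeOH, rt
Reagents that add atoms: none
Why: Krapcho dealkoxycarbonylation removes both activating esters without acid (no iminium at C9a, so C9 cannot epimerise), and C1 and C3 then settle by enolisation in the most stable trans-fused quinolizidinone (3-methyl equatorial, 1-alkyl axial to avoid the peri clash with the equatorial C9 chain), which is (1R,3R) beside (9S,9aS) and its mirror image in the other half.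

**Compound list**
1 | 5-chloropent-1-ene | C=CCCCCl | starting material
2 | chlorobis(cyclopentadienyl)(5-chloropentyl)zirconium | ClCCCCC[Zr](Cl)(C1C=CC=C1)C1C=CC=C1 | intermediate
3 | cyclopent-2-en-1-one | O=C1C=CCC1 | starting material
4 | methyl bromoacetate | COC(=O)CBr | starting material
5 | {[(3S)-3-(5-chloropentyl)cyclopent-1-en-1-yl]oxy}trimethylsilane | C[Si](C)(C)OC1=C[C@@H](CCCCCCl)CC1 | intermediate
6 | lithium (3S)-3-(5-chloropentyl)cyclopent-1-en-1-olate | [Li+].[O-]C1=C[C@@H](CCCCCCl)CC1 | intermediate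
7 | methyl 2-[(1R,2S)-2-(5-chloropentyl)-5-oxocyclopentyl]acetate | O=C1CC[C@H](CCCCCCl)[C@H]1CC(=O)OC | intermediate
8 | methyl 2-[(1R,2S,5E)-2-(5-chloropentyl)-5-(hydroxyimino)cyclopentyl]acetate | O/N=C1\CC[C@H](CCCCCCl)[C@H]1CC(=O)OC | intermediate
9 | methyl 2-[(2R,3S)-3-(5-chloropentyl)-6-{[(trifluoromethyl)sulfonyl]oxy}-2,3,4,5-tetrahydropyridin-2-yl]acetate | N1=C(OS(=O)(=O)C(F)(F)F)CC[C@H](CCCCCCl)[C@H]1CC(=O)OC | intermediate
10 | methyl 2-[(2R,3S)-3-(5-chloropentyl)-2,3,4,5-tetrahydropyridin-2-yl]acetate | N1=CCC[C@H](CCCCCCl)[C@H]1CC(=O)OC | intermediate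
11 | methyl 2-[(2R,3S)-3-(5-chloropentyl)piperidin-2-yl]acetate | N1CCC[C@H](CCCCCCl)[C@H]1CC(=O)OC | intermediate
12 | methyl methacrylate | COC(=O)C(C)=C | starting material
13 | methyl 3-[(2R,3S)-3-(5-chloropentyl)-2-(2-methoxy-2-oxoethyl)piperidin-1-yl]-2-methylpropanoate (side-chain methyl centre undefined) | COC(=O)C(C)CN1CCC[C@H](CCCCCCl)[C@H]1CC(=O)OC | intermediate
14 | methyl (3R,9S,9aS)-9-(5-chloropentyl)-3-methyl-2-oxooctahydro-2H-quinolizine-1-carboxylate (C1 epimers/enol) | C[C@@H]1CN2CCC[C@H](CCCCCCl)[C@H]2C(C(=O)OC)C1=O | intermediate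
15 | {[(3R)-3-(5-chloropentyl)cyclopent-1-en-1-yl]oxy}trimethylsilane | C[Si](C)(C)OC1=C[C@H](CCCCCCl)CC1 | intermediate
16 | lithium (3R)-3-(5-chloropentyl)cyclopent-1-en-1-olate | [Li+].[O-]C1=C[C@H](CCCCCCl)CC1 | intermediate
17 | methyl 2-[(1S,2R)-2-(5-chloropentyl)-5-oxocyclopentyl]acetate | O=C1CC[C@@H](CCCCCCl)[C@@H]1CC(=O)OC | intermediate
18 | methyl 2-[(1S,2R,5E)-2-(5-chloropentyl)-5-(hydroxyimino)cyclopentyl]acetate | O/N=C1\CC[C@@H](CCCCCCl)[C@@H]1CC(=O)OC | intermediate
19 | methyl 2-[(2S,3R)-3-(5-chloropentyl)-6-{[(trifluoromethyl)sulfonyl]oxy}-2,3,4,5-tetrahydropyridin-2-yl]acetate | N1=C(OS(=O)(=O)C(F)(F)F)CC[C@@H](CCCCCCl)[C@@H]1CC(=O)OC | intermediate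
20 | methyl 2-[(2S,3R)-3-(5-chloropentyl)-2,3,4,5-tetrahydropyridin-2-yl]acetate | N1=CCC[C@@H](CCCCCCl)[C@@H]1CC(=O)OC | intermediate
21 | methyl 2-[(2S,3R)-3-(5-chloropentyl)piperidin-2-yl]acetate | N1CCC[C@@H](CCCCCCl)[C@@H]1CC(=O)OC | intermediate
22 | methyl 3-[(2S,3R)-3-(5-chloropentyl)-2-(2-methoxy-2-oxoethyl)piperidin-1-yl]-2-methylpropanoate (side-chain methyl centre undefined) | COC(=O)C(C)CN1CCC[C@@H](CCCCCCl)[C@@H]1CC(=O)OC | intermediate
23 | methyl 3-[(2S,3R)-3-(5-iodopentyl)-2-(2-methoxy-2-oxoethyl)piperidin-1-yl]-2-methylpropanoate | COC(=O)C(C)CN1CCC[C@@H](CCCCCI)[C@@H]1CC(=O)OC | intermediate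
24 | methyl (3R,9S,9aS)-9-(5-chloropentyl)-1-{5-[(2S,3R)-1-(3-methoxy-2-methyl-3-oxopropyl)-2-(2-methoxy-2-oxoethyl)piperidin-3-yl]pentyl}-3-methyl-2-oxooctahydro-2H-quinolizine-1-carboxylate (C1 undefined) | C[C@@H]1CN2CCC[C@H](CCCCCCl)[C@H]2C(C(=O)OC)(CCCCC[C@@H]3CCCN(CC(C)C(=O)OC)[C@H]3CC(=O)OC)C1=O | intermediate
25 | methyl (3R,9S,9aS)-9-(5-chloropentyl)-1-{5-[(3S,9R,9aR)-1-(methoxycarbonyl)-3-methyl-2-oxooctahydro-2H-quinolizin-9-yl]pentyl}-3-methyl-2-oxooctahydro-2H-quinolizine-1-carboxylate (C1 centres undefined) | C[C@@H]1CN2CCC[C@H](CCCCCCl)[C@H]2C(C(=O)OC)(CCCCC[C@@H]3CCCN4C[C@H](C)C(=O)C(C(=O)OC)[C@@H]34)C1=O | intermediate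
26 | the 9-(5-iodopentyl) analogue of 25 | C[C@@H]1CN2CCC[C@H](CCCCCI)[C@H]2C(C(=O)OC)(CCCCC[C@@H]3CCCN4C[C@H](C)C(=O)C(C(=O)OC)[C@@H]34)C1=O | intermediate
27 | dimethyl petrosin A 1,1′-dicarboxylate (16-membered macrocycle; each C1 carries CO2Me and the pentamethylene bridge from C9 of the other unit; 3R,9S,9aS and 3S,9R,9aR; C1 centres undefined) | C[C@@H]1CN2CCC[C@H](CCCCC5)[C@H]2C(C(=O)OC)(CCCCC[C@@H]3CCCN4C[C@H](C)C(=O)C5(C(=O)OC)[C@@H]34)C1=O | intermediate
28 | petrosin A | C[C@@H]1CN2CCC[C@@H]3CCCCC[C@@H]4C(=O)[C@@H](C)CN5CCC[C@@H](CCCCC[C@@H](C1=O)[C@H]32)[C@H]45 | target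

**Totals**
Total step count: 14. Longest linear sequence: 10 steps (1, 6, 7, 8, 9, 10, 11, 12, 13, 14). If the two halves are obtained in about 95:5 er (an estimate; cyclopentenone is a demanding substrate for this addition), the heterochiral dimer is about 90% of the material. The homochiral, twofold-symmetric diastereomer is removed at 27 or 28 by chromatography or crystallisation.

**Three steps most likely to fail**

1. Step 4 (the new reductive Beckmann ring expansion; it is repeated on the mirror-image oxime in step 8). Risks are over-triflation, poor hydride capture of the imidoyl triflate, or a regioisomer from residual Z-oxime. The fallback uses known chemistry and sets out from 8. A classical Beckmann rearrangement (p-TsCl, pyridine, then aqueous K2CO3/dioxane) gives the lactam methyl 2-[(2R,3S)-3-(5-chloropentyl)-6-oxopiperidin-2-yl]acetate F1. O-Methylation with Me3OBF4 in CH2Cl2 gives the lactim ether methyl 2-[(2R,3S)-3-(5-chloropentyl)-6-methoxy-2,3,4,5-tetrahydropyridin-2-yl]acetate F2. NaBH4 in MeOH reduces F2 and the route is rejoined at 11. In the mirror-image series the same detour runs from 18 through the lactam methyl 2-[(2S,3R)-3-(5-chloropentyl)-6-oxopiperidin-2-yl]acetate F3 and the lactim ether methyl 2-[(2S,3R)-3-(5-chloropentyl)-6-methoxy-2,3,4,5-tetrahydropyridin-2-yl]acetate F4 to 21.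

2. Step 2 (and its mirror image, step 6). The weak point is the bromoacetate alkylation of the lithium enolate (proton transfer, loss of regiochemistry, dialkylation). The fallback sets out from silyl enol ether 5, now isolated by distillation. MeLi then allyl bromide, a faster and cleaner electrophile, gives (2R,3S)-3-(5-chloropentyl)-2-(prop-2-en-1-yl)cyclopentan-1-one F5. Oxidative cleavage with RuCl3 (cat.)/NaIO4 gives 2-[(1R,2S)-2-(5-chloropentyl)-5-oxocyclopentyl]acetic acid F6. Esterification with Me3SiCHN2 in MeOH returns to 7. In the mirror-image series the detour runs from 15 through (2S,3R)-3-(5-chloropentyl)-2-(prop-2-en-1-yl)cyclopentan-1-one F7 and 2-[(1S,2R)-2-(5-chloropentyl)-5-oxocyclopentyl]acetic acid F8 to 17.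

3. Step 13 (macrocyclisation that creates a quaternary centre). If C-alkylation is too slow or O-alkylation and oligomers win, the ring is closed by an aldol condensation instead, setting out from 25. Krapcho dealkoxycarbonylation (LiCl, H2O, DMSO, 150 °C) gives the chloro diketone (1R,3R,9S,9aS)-9-(5-chloropentyl)-3-methyl-1-{5-[(3S,9R,9aS)-3-methyl-2-oxooctahydro-2H-quinolizin-9-yl]pentyl}octahydro-2H-quinolizin-2-one F9. Kornblum oxidation (NaI, NaHCO3, DMSO, 110 °C) gives the aldehyde 5-[(1R,3R,9S,9aS)-3-methyl-1-{5-[(3S,9R,9aS)-3-methyl-2-oxooctahydro-2H-quinolizin-9-yl]pentyl}-2-oxooctahydro-2H-quinolizin-9-yl]pentanal F10. Intramolecular aldol condensation (KOH cat., MeOH, reflux, high dilution) can dehydrate only at C1 of the second unit, the one α-carbon with two hydrogens, and gives the macrocyclic exocyclic enone 1′-(bridge-ylidene)petrosin A (alkene geometry undefined) F11. Hydrogenation (H2, Pd/C, EtOAc) and DBU/MeOH equilibration rejoin the route at 28.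

**Further compounds**
F1 | step 4 | methyl 2-[(2R,3S)-3-(5-chloropentyl)-6-oxopiperidin-2-yl]acetate | N1C(=O)CC[C@H](CCCCCCl)[C@H]1CC(=O)OC
F2 | step 4 | methyl 2-[(2R,3S)-3-(5-chloropentyl)-6-methoxy-2,3,4,5-tetrahydropyridin-2-yl]acetate | N1=C(OC)CC[C@H](CCCCCCl)[C@H]1CC(=O)OC
F3 | step 8 | methyl 2-[(2S,3R)-3-(5-chloropentyl)-6-oxopiperidin-2-yl]acetate | N1C(=O)CC[C@@H](CCCCCCl)[C@@H]1CC(=O)OC
F4 | step 8 | methyl 2-[(2S,3R)-3-(5-chloropentyl)-6-methoxy-2,3,4,5-tetrahydropyridin-2-yl]acetate | N1=C(OC)CC[C@@H](CCCCCCl)[C@@H]1CC(=O)OC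
F5 | step 2 | (2R,3S)-3-(5-chloropentyl)-2-(prop-2-en-1-yl)cyclopentan-1-one | O=C1CC[C@H](CCCCCCl)[C@H]1CC=C
F6 | step 2 | 2-[(1R,2S)-2-(5-chloropentyl)-5-oxocyclopentyl]acetic acid | O=C1CC[C@H](CCCCCCl)[C@H]1CC(=O)O
F7 | step 6 | (2S,3R)-3-(5-chloropentyl)-2-(prop-2-en-1-yl)cyclopentan-1-one | O=C1CC[C@@H](CCCCCCl)[C@@H]1CC=C
F8 | step 6 | 2-[(1S,2R)-2-(5-chloropentyl)-5-oxocyclopentyl]acetic acid | O=C1CC[C@@H](CCCCCCl)[C@@H]1CC(=O)O
F9 | step 13 | (1R,3R,9S,9aS)-9-(5-chloropentyl)-3-methyl-1-{5-[(3S,9R,9aS)-3-methyl-2-oxooctahydro-2H-quinolizin-9-yl]pentyl}octahydro-2H-quinolizin-2-one | C[C@@H]1CN2CCC[C@H](CCCCCCl)[C@H]2[C@@H](CCCCC[C@@H]3CCCN4C[C@H](C)C(=O)C[C@@H]34)C1=O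
F10 | step 13 | 5-[(1R,3R,9S,9aS)-3-methyl-1-{5-[(3S,9R,9aS)-3-methyl-2-oxooctahydro-2H-quinolizin-9-yl]pentyl}-2-oxooctahydro-2H-quinolizin-9-yl]pentanal | C[C@@H]1CN2CCC[C@H](CCCCC=O)[C@H]2[C@@H](CCCCC[C@@H]3CCCN4C[C@H](C)C(=O)C[C@@H]34)C1=O
F11 | step 13 | macrocyclic exocyclic enone: petrosin A skeleton with C1 of the 9R unit joined to the bridge by C=C (alkene geometry undefined) | C[C@@H]1CN2CCC[C@H](CCCCC=5)[C@H]2[C@@H](CCCCC[C@@H]3CCCN4C[C@H](C)C(=O)C5[C@@H]34)C1=O
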